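The furan ring is disconnected at O1–C2 and C3–C3a, which uncovers an (E)-propenylarene carrying the C2 aryl and C3 methyl groups and a dearomatized, allyl-bearing methoxyphenol. In one operation an acid-ionized quinone monoketal adds this alkene in a cationic formal [3+2] cycloaddition: the allyl-bearing ring carbon becomes C3a, the dienone oxygen becomes O1, and every substituent of the target is in place. The step exploits the fact that the C7 allyl, C6 hydroxyl and C5 methoxy of the benzo ring are what a C3a-allyl 5-methoxy-6-oxo dienone gives after one [3,3] shift across C7a=C7. The precursor is 2-allyl-4,4,5-trimethoxycyclohexa-2,5-dienone plus (E)-isoelemicin.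

Key step: step 6

Remark: all chiral intermediates are racemic; each SMILES shows one enantiomer of the relative configuration, and centres that are not controlled carry no descriptor.

Step 1
Reactants: 1 3,4-dimethoxyphenol; 2 allyl bromide
Product: 3 allyl 3,4-dimethoxyphenyl ether
Conditions: K2CO3, acetone, reflux
Reagents that add atoms: none
Why: Williamson ether synthesis, in which the phenoxide formed by K2CO3 displaces bromide from the allylic halide by SN2 and O-alkylation is favoured in acetone.

Step 2
Reactants: 3 allyl 3,4-dimethoxyphenyl ether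
Product: 5 2-allyl-4,5-dimethoxyphenol, via ortho-dienone 4 (not isolated)
Conditions: N,N-diethylaniline, 195 °C, argon
Reagents that add atoms: none
Why: Aromatic Claisen rearrangement, a concerted [3,3] shift that should favour the ortho carbon not flanked by the C3 methoxy group and gives dienone 4, which tautomerizes to the phenol.

Step 3
Reactants: 5 2-allyl-4,5-dimethoxyphenol
Product: 6 2-allyl-4,4,5-trimethoxycyclohexa-2,5-dien-1-one
Conditions: PhI(OAc)2, MeOH, 0 °C
Reagents that add atoms: methanol, CO
Why: Oxidative dearomatization of a para-methoxyphenol with a hypervalent iodine reagent, in which methanol adds at the methoxy-bearing para carbon as iodobenzene leaves to give the para-quinone monoketal while the isolated allyl alkene is not touched.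

Step 4
Reactants: 7 3,4,5-trimethoxybenzaldehyde; 8 ethylmagnesium bromide
Product: 9 rac-1-(3,4,5-trimethoxyphenyl)propan-1-ol
Conditions: THF, 0 °C → rt; sat. aq NH4Cl
Reagents that add atoms: none
Why: Grignard addition to a non-enolizable aryl aldehyde should give the racemic secondary benzylic alcohol cleanly.

Step 5
Reactants: 9 rac-1-(3,4,5-trimethoxyphenyl)propan-1-ol
Product: 10 (E)-1,2,3-trimethoxy-5-(prop-1-enyl)benzene ((E)-isoelemicin)
Conditions: TsOH·H2O (cat.), toluene, reflux, Dean–Stark, short reaction time
Reagents that add atoms: none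
Why: Acid-catalysed E1 dehydration through the benzylic cation gives the conjugated alkene, and reversible protonation should settle it on the more stable E isomer.

Step 6
Reactants: 6 2-allyl-4,4,5-trimethoxycyclohexa-2,5-dien-1-one; 10 (E)-isoelemicin
Product: 14 rac-(2R,3R)-3a-allyl-5-methoxy-3-methyl-2-(3,4,5-trimethoxyphenyl)-3,3a-dihydro-1-benzofuran-6(2H)-one (2,3-trans; both C3a epimers), via oxocarbenium ion 11 (not isolated), via benzylic cation 12 (not isolated), via O-methyl oxocarbenium ion 13 (not isolated)
Conditions: TMSOTf (0.3 equiv), 10 (1.5 equiv), MeCN, −40 → 0 °C; sat. aq NaHCO3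
Reagents that add atoms: none
Why: TMSOTf strips one ketal methoxy from 6 to give oxocarbenium ion 11, whose allyl-bearing C2 is the electrophilic terminus; the β-carbon of 10 bonds there (C3–C3a, quaternary centre) to give benzylic cation 12, the dienone oxygen closes onto it (O1–C2) to give 13, and transfer of the O-methyl of 13 to the methoxysilane released at the start yields 14 with net loss of dimethyl ether and return of the silyl triflate. This is the acid-promoted formal [3+2] cycloaddition of para-quinone monoketals with (E)-propenylarenes known from the burchellin-type hydrobenzofuranoid neolignans. The dihydrofuran ring is the only ring closed, stepwise and polar, by 5-exo-type capture of the benzylic cation by the carbonyl oxygen after the intermolecular C–C bond has formed. C2 and C3 should come out trans because cation 12 rotates freely and closes with aryl and methyl on opposite faces of the new ring, as the E-alkene already places them, whereas C3a is not controlled and both epimers are carried on because that centre is destroyed in step 7. The step needs attack at C2 rather than C6 and O- rather than C-capture: the C5 methoxy makes C6 the nucleophilic α-carbon of a vinylogous ester so that only C2 is electrophilic, any bicyclo[3.2.1]octenedione from C6-capture (F1 below) should re-ionize under the acid at 0 °C and drain into the more stable O-closed 14, and the isolated allyl alkene is far less nucleophilic than the styrene and should stay out of the reaction.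

Step 7
Reactants: 14 rac-(2R,3R)-3a-allyl-5-methoxy-3-methyl-2-(3,4,5-trimethoxyphenyl)-3,3a-dihydro-1-benzofuran-6(2H)-one
Product: 16 rac-(2R,3R)-7-allyl-5-methoxy-3-methyl-2-(3,4,5-trimethoxyphenyl)-2,3-dihydro-1-benzofuran-6-ol, via keto tautomer 15 (not isolated)
Conditions: 1,2-dichlorobenzene, 180 °C, argon
Reagents that add atoms: none
Why: Cope rearrangement of the 1,5-diene CH2=CH–CH2–C3a–C7a=C7 moves the allyl to C7 and gives keto tautomer 15, whose enolization to the phenol is irreversible and erases the C3a centre, while allyl that moves toward the methoxy-blocked C5 cannot aromatize there and should be fed back to the same phenol by further [3,3] shifts at this temperature.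

Step 8
Reactants: 16 rac-(2R,3R)-7-allyl-5-methoxy-3-methyl-2-(3,4,5-trimethoxyphenyl)-2,3-dihydro-1-benzofuran-6-ol
Product: 17 rac-(2R,3R)-7-allyl-5-methoxy-3-methyl-2-(3,4,5-trimethoxyphenyl)-2,3-dihydro-1-benzofuran-6-yl acetate
Conditions: Ac2O, pyridine, DMAP (cat.), CH2Cl2, rt
Reagents that add atoms: acetic anhydride, CC(=O)OC(C)=O
Why: DMAP-catalysed O-acylation masks the phenol so that the oxidant of the next step cannot turn it into a quinone methide or a chromene through the ortho allyl group.

Step 9
Reactants: 17 rac-(2R,3R)-7-allyl-5-methoxy-3-methyl-2-(3,4,5-trimethoxyphenyl)-2,3-dihydro-1-benzofuran-6-yl acetate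
Product: 18 7-allyl-5-methoxy-3-methyl-2-(3,4,5-trimethoxyphenyl)-1-benzofuran-6-yl acetate
Conditions: DDQ (1.3 equiv), dry 1,4-dioxane, 80 °C
Reagents that add atoms: none
Why: DDQ dehydrogenation, in which hydride abstraction from C2 (benzylic and α to O1) gives an oxocarbenium ion that loses the C3 proton, is the established way from 2-aryl-3-methyl-2,3-dihydrobenzofurans to benzofurans and removes both remaining stereocentres, with dry solvent keeping oxidation of the allyl methylene down.

Step 10
Reactants: 18 7-allyl-5-methoxy-3-methyl-2-(3,4,5-trimethoxyphenyl)-1-benzofuran-6-yl acetate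
Product: 19 7-allyl-5-methoxy-3-methyl-2-(3,4,5-trimethoxyphenyl)-1-benzofuran-6-ol (target CNP0110777.0)
Conditions: K2CO3 (cat.), MeOH, rt, argon
Reagents that add atoms: none
Why: Base-catalysed transesterification of the aryl acetate with methanol frees the phenol under conditions too mild to shift the allyl double bond into conjugation.

Compound list
1 | 3,4-dimethoxyphenol | COc1ccc(O)cc1OC | starting material
2 | allyl bromide | C=CCBr | starting material
3 | allyl 3,4-dimethoxyphenyl ether | C=CCOc1ccc(OC)c(OC)c1 | intermediate
4 | rac-6-allyl-3,4-dimethoxycyclohexa-2,4-dien-1-one (not isolated) | C=CCC1C=C(OC)C(OC)=CC1=O | intermediate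
5 | 2-allyl-4,5-dimethoxyphenol | C=CCc1cc(OC)c(OC)cc1O | intermediate
6 | 2-allyl-4,4,5-trimethoxycyclohexa-2,5-dien-1-one | C=CCC1=CC(OC)(OC)C(OC)=CC1=O | intermediate
7 | 3,4,5-trimethoxybenzaldehyde | O=Cc1cc(OC)c(OC)c(OC)c1 | starting material
8 | ethylmagnesium bromide | CC[Mg]Br | starting material
9 | rac-1-(3,4,5-trimethoxyphenyl)propan-1-ol | CCC(O)c1cc(OC)c(OC)c(OC)c1 | intermediate
10 | (E)-1,2,3-trimethoxy-5-(prop-1-enyl)benzene ((E)-isoelemicin) | C/C=C/c1cc(OC)c(OC)c(OC)c1 | intermediate
11 | (5-allyl-2-methoxy-4-oxocyclohexa-2,5-dien-1-ylidene)(methyl)oxonium, triflate counter-ion (not isolated) | C=CCC1=CC(=[O+]C)C(OC)=CC1=O | intermediate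
12 | 1-(3,4,5-trimethoxyphenyl)-2-(1-allyl-3,4-dimethoxy-6-oxocyclohexa-2,4-dien-1-yl)propan-1-ylium, triflate counter-ion (not isolated) | C=CCC1(C(C)[CH+]c2cc(OC)c(OC)c(OC)c2)C=C(OC)C(OC)=CC1=O | intermediate
13 | O6-methyl oxocarbenium ion of 14, 2,3-trans, triflate counter-ion (not isolated) | C=CCC12C=C(OC)C(=[O+]C)C=C1O[C@@H](c1cc(OC)c(OC)c(OC)c1)[C@@H]2C | intermediate
14 | rac-(2R,3R)-3a-allyl-5-methoxy-3-methyl-2-(3,4,5-trimethoxyphenyl)-3,3a-dihydro-1-benzofuran-6(2H)-one, both C3a epimers | C=CCC12C=C(OC)C(=O)C=C1O[C@@H](c1cc(OC)c(OC)c(OC)c1)[C@@H]2C | intermediate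
15 | rac-(2R,3R)-7-allyl-5-methoxy-3-methyl-2-(3,4,5-trimethoxyphenyl)-3,7-dihydro-1-benzofuran-6(2H)-one, C7 not defined (not isolated) | C=CCC1C(=O)C(OC)=CC2=C1O[C@@H](c1cc(OC)c(OC)c(OC)c1)[C@@H]2C | intermediate
16 | rac-(2R,3R)-7-allyl-5-methoxy-3-methyl-2-(3,4,5-trimethoxyphenyl)-2,3-dihydro-1-benzofuran-6-ol | C=CCc1c(O)c(OC)cc2c1O[C@@H](c1cc(OC)c(OC)c(OC)c1)[C@@H]2C | intermediate
17 | rac-(2R,3R)-7-allyl-5-methoxy-3-methyl-2-(3,4,5-trimethoxyphenyl)-2,3-dihydro-1-benzofuran-6-yl acetate | C=CCc1c(OC(C)=O)c(OC)cc2c1O[C@@H](c1cc(OC)c(OC)c(OC)c1)[C@@H]2C | intermediate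
18 | 7-allyl-5-methoxy-3-methyl-2-(3,4,5-trimethoxyphenyl)-1-benzofuran-6-yl acetate | C=CCc1c(OC(C)=O)c(OC)cc2c(C)c(-c3cc(OC)c(OC)c(OC)c3)oc12 | intermediate
19 | 7-allyl-5-methoxy-3-methyl-2-(3,4,5-trimethoxyphenyl)-1-benzofuran-6-ol | C=CCc1c(O)c(OC)cc2c(C)c(-c3cc(OC)c(OC)c(OC)c3)oc12 | target

Total step count: 10
Longest linear sequence: 8 steps (steps 1, 2, 3, 6, 7, 8, 9, 10 from 3,4-dimethoxyphenol; the alkene branch, steps 4 and 5, joins at step 6)

Steps most likely to fail

Step 6. The benzylic cation may be captured by ring carbon C6 instead of by oxygen, with the equilibration toward the O-closed product staying incomplete, while the acid oligomerizes the electron-rich alkene in the meantime. The fallback sets out again from 6 and 10 and splits the union into two separate operations. TMSOTf (cat.) in CH2Cl2 at −78 °C with a cold quench should give the kinetic [5+2] adduct, rac-5-allyl-3-methoxy-6-methyl-7-(3,4,5-trimethoxyphenyl)bicyclo[3.2.1]oct-3-ene-2,8-dione (6,7-trans) F1, which is isolated free of excess alkene. F1 is then isomerized on its own with TsOH in MeCN at rt to 40 °C, the known acid-induced change of bicyclo[3.2.1]octanoid into hydrobenzofuranoid neolignans (heterolysis of the C1–C7 bond back to cation 12, then closure on oxygen). This returns to the route at 14.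

Step 9. DDQ may abstract hydride from the allyl methylene, which is both benzylic and allylic, in competition with C2–H, so that the side chain is oxidized, or the electron-rich benzofuran may be oxidized further. The fallback sets out from 16 and uses the free phenol to direct the oxidation instead of protecting it. Ag2O in CH2Cl2 at rt should oxidize this 2,6-disubstituted para-alkylphenol at C3–H to the para-quinone methide, rac-7-allyl-5-methoxy-3-methyl-2-(3,4,5-trimethoxyphenyl)-1-benzofuran-6(2H)-one F2 (C3=C3a double bond). A catalytic amount of Et3N then removes the vinylogously acidic C2–H, so that F2 tautomerizes to the aromatic benzofuran. This arrives directly at 19 and leaves out 17 and 18.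

Step 7. The allyl group may travel toward the methoxy-bearing C5 and on to O6 and stall there, or the cross-conjugated dienone may fragment or polymerize at the temperature the shift needs. The fallback replaces the carbon-to-carbon relay by an oxygen-to-carbon one that never builds the quaternary C3a; it sets out from 2 and 10. Isovanillin (3-hydroxy-4-methoxybenzaldehyde, bought) is O-allylated with 2 (K2CO3, DMF) to 3-(allyloxy)-4-methoxybenzaldehyde F3. Baeyer–Villiger oxidation (mCPBA, CH2Cl2) gives 3-(allyloxy)-4-methoxyphenyl formate F4, which is methanolysed (K2CO3, MeOH) to 3-(allyloxy)-4-methoxyphenol F5. Oxidative [3+2] cycloaddition of F5 with 10 (PhI(OCOCF3)2, hexafluoroisopropanol/CH2Cl2, 0 °C), the known hypervalent-iodine coupling of para-methoxyphenols with propenylarenes, should give rac-(2R,3R)-6-(allyloxy)-5-methoxy-3-methyl-2-(3,4,5-trimethoxyphenyl)-2,3-dihydro-1-benzofuran F6. An aromatic Claisen rearrangement (N,N-diethylaniline, 200 °C) can deliver the allyl only to C7, because C5 carries the methoxy group. It passes through the same keto tautomer 15 and returns to the route at 16.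

Further compounds
F1 | step 6 | rac-5-allyl-3-methoxy-6-methyl-7-(3,4,5-trimethoxyphenyl)bicyclo[3.2.1]oct-3-ene-2,8-dione, 6,7-trans, aryl exo or endo not defined | C=CCC12C=C(OC)C(=O)C(C1=O)[C@@H](c1cc(OC)c(OC)c(OC)c1)[C@@H]2C
F2 | step 9 | rac-7-allyl-5-methoxy-3-methyl-2-(3,4,5-trimethoxyphenyl)-1-benzofuran-6(2H)-one | C=CCC1=C2OC(c3cc(OC)c(OC)c(OC)c3)C(C)=C2C=C(OC)C1=O
F3 | step 7 | 3-(allyloxy)-4-methoxybenzaldehyde | C=CCOc1cc(C=O)ccc1OC
F4 | step 7 | 3-(allyloxy)-4-methoxyphenyl formate | C=CCOc1cc(OC=O)ccc1OC
F5 | step 7 | 3-(allyloxy)-4-methoxyphenol | C=CCOc1cc(O)ccc1OC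
F6 | step 7 | rac-(2R,3R)-6-(allyloxy)-5-methoxy-3-methyl-2-(3,4,5-trimethoxyphenyl)-2,3-dihydro-1-benzofuran | c1c(OCC=C)c(OC)cc2c1O[C@@H](c1cc(OC)c(OC)c(OC)c1)[C@@H]2C
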